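**Strategy.** Ring atoms: C1 = C(Me)(chlorovinyl), C2 = CH2, C3 = CBr(CH2Br), C4 = CHCl, C5 = CH2, C6 = CHCl. The route rests on forming C1–C2 by a 1,2-shift: the cyclohexane arises by ring contraction of (R)-2,6-dimethylcyclohepta-2,5-dien-1-ol. A chloronium-triggered semipinacol shift exploits the vicinal pair quaternary C1 / neopentyl C6–Cl. In one operation it makes the six-membered ring, the quaternary centre and the C6–Cl bond cis to the extruded formyl (future chlorovinyl) carbon; chirality is relayed from a CBS-set carbinol that disappears. The cycloheptadienol comes from 3-methylanisole by Birch reduction and chloro(methyl)carbene ring expansion.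

Key step: step 5

Remark on the chemistry (assumption): in step 5 chlorine is assumed to be delivered to the alkene face syn to the hydrogen-bonded hydroxyl. If the anti face reacted productively instead, (R)-Me-CBS in step 4 would supply the carbinol needed for the same product.

Step 1
Reactants: 1 3-methylanisole
Product: 2 1-methoxy-5-methylcyclohexa-1,4-diene
Conditions: Li, liq. NH3, THF, t-BuOH, −78 to −33 °C; then MeOH
Reagents that add atoms: none
Why: Birch reduction: the donor groups OMe and Me stay on the two remaining double bonds, which gives the 2,5-dihydroanisole with a regiodefined enol ether; no stereocentre is formed.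

Step 2
Reactants: 2 1-methoxy-5-methylcyclohexa-1,4-diene
Product: 3 7-chloro-1-methoxy-3,7-dimethylbicyclo[4.1.0]hept-3-ene (racemic, both C7 epimers)
Conditions: CH3CHCl2, n-BuLi, Et2O, −35 °C to rt
Reagents that add atoms: 1,1-dichloroethane CC(Cl)Cl
Why: Halocarbene cyclopropanation: the chloro(methyl)carbenoid from α-elimination of 1,1-dichloroethyllithium should add to the electron-rich enol-ether double bond in preference to the trisubstituted alkene; the new stereocentres form as a racemic epimer mixture and are all erased in step 3.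

Step 3
Reactants: 3 7-chloro-1-methoxy-3,7-dimethylbicyclo[4.1.0]hept-3-ene
Product: 5 2,6-dimethylcyclohepta-2,5-dien-1-one, via hemiketal 4 (not isolated)
Conditions: AgNO3, NaHCO3, acetone–H2O, 0 °C to rt
Reagents that add atoms: water O
Why: Silver-assisted disrotatory electrocyclic opening of the chlorocyclopropane (halocyclopropane ring expansion of an enol ether) gives the methoxy-stabilised 2-methylallyl cation, water adds at the oxocarbenium carbon and hemiketal 4 loses methanol, which fixes the carbonyl next to the new C(Me)=CH unit; the endo-chloro epimer should open directly and the exo-chloro epimer more slowly with methoxy assistance.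

Step 4
Reactants: 5 2,6-dimethylcyclohepta-2,5-dien-1-one
Product: 6 (R)-2,6-dimethylcyclohepta-2,5-dien-1-ol
Conditions: (S)-Me-CBS (15 mol %), catecholborane, toluene, −78 °C; aq. work-up
Reagents that add atoms: none
Why: Corey–Bakshi–Shibata reduction: the α-methyl-alkenyl arm acts as the large group, so the (S)-oxazaborolidine should deliver hydride to give the (R)-carbinol, and catecholborane at −78 °C should spare both alkenes.

Step 5
Reactants: 6 (R)-2,6-dimethylcyclohepta-2,5-dien-1-ol (locants: C1 carbinol, C2 methyl-bearing alkene carbon, C3 =CH, C7 ring CH2 next to C1)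
Product: 7 (1S,6S)-6-chloro-1,3-dimethylcyclohex-3-ene-1-carbaldehyde
Conditions: NCS (1.05 equiv), (PhO)2P(O)OH (10 mol %), CH2Cl2, −40 to −20 °C
Reagents that add atoms: N-chlorosuccinimide O=C1CCC(=O)N1Cl
Why: Proposed new method: chlorine is delivered from hydrogen-bonded NCS/phosphoric acid to C3 of the allylic alkene on the face of the pseudo-axial OH, and as the chloronium opens at the tertiary C2 the anti-periplanar ring bond C1–C7 migrates to C2 with push from the carbinol oxygen, so C1 leaves the ring as the formyl group (semipinacol 1,2-shift, ring contraction 7 to 6). The closest known reaction types are the halonium-induced semipinacol rearrangement of tertiary allylic alcohols with N-haloimides and the Lewis-acid ring contraction of 2,3-epoxy silyl ethers to β-siloxy aldehydes; here the type is extended to a secondary cycloheptenol with an alkyl shift. The six-membered ring is closed by the suprafacial 1,2-alkyl shift of C7 from C1 to C2 and not by a cyclisation, so no Baldwin mode applies. Both new stereocentres follow from the carbinol centre of 6, which is destroyed: syn-directed chlorination fixes the C–Cl carbon (6S) and anti migration fixes the quaternary carbon (1S), which places Cl cis to CHO. The step needs reaction at the allylic-alcohol alkene and not at the remote trisubstituted alkene, which hydroxyl-directed delivery and the internal 1,2-shift (only this chloronium is trapped productively) should secure. It also needs carbon and not hydride migration, which A(1,2) strain with the 2-methyl group should secure by holding the carbinol C–H in the alkene plane and the C1–C7 bond anti to the forming C–Cl bond.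

Step 6
Reactants: 7 (1S,6S)-6-chloro-1,3-dimethylcyclohex-3-ene-1-carbaldehyde
Product: 8 (4S,5S)-4-chloro-5-[(Z)-2-chloroethenyl]-1,5-dimethylcyclohex-1-ene
Conditions: Ph3P(CH2Cl)Cl, NaHMDS, THF, −78 °C; then 7, −78 to 0 °C
Reagents that add atoms: (chloromethyl)triphenylphosphonium chloride ClC[P+](c1ccccc1)(c1ccccc1)c1ccccc1.[Cl-]
Why: Wittig chloromethylenation of a non-enolisable aldehyde: the α-chloro ylide under lithium-free conditions should favour the cis-oxaphosphetane and so the Z-chloroalkene, with the minor E isomer removed by chromatography; no ring stereocentre is touched.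

Step 7
Reactants: 8 (4S,5S)-4-chloro-5-[(Z)-2-chloroethenyl]-1,5-dimethylcyclohex-1-ene
Product: 9 (1R,3S,4S,6S)-4-chloro-3-[(Z)-2-chloroethenyl]-1,3-dimethyl-7-oxabicyclo[4.1.0]heptane
Conditions: mCPBA, NaHCO3, CH2Cl2, 0 °C
Reagents that add atoms: mCPBA OOC(=O)c1cccc(Cl)c1
Why: Prilezhaev epoxidation: the trisubstituted ring alkene should react while the chlorovinyl group is deactivated, and the peracid should approach the face of the C1 methyl group, anti to the pseudo-axial chlorovinyl group and the C6–Cl dipole, which sets both epoxide carbons.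

Step 8
Reactants: 9 (1R,3S,4S,6S)-4-chloro-3-[(Z)-2-chloroethenyl]-1,3-dimethyl-7-oxabicyclo[4.1.0]heptane
Product: 10 (1S,4S,5S)-5-chloro-4-[(Z)-2-chloroethenyl]-4-methyl-2-methylidenecyclohexan-1-ol
Conditions: Al(OiPr)3 (cat.), toluene, 110 °C
Reagents that add atoms: none
Why: Aluminium-alkoxide epoxide-to-allylic-alcohol isomerisation (syn β-elimination through a cyclic transition state): the tertiary C–O bond breaks with removal of a methyl hydrogen, which is less hindered than the neopentyl C2 hydrogens, and the C4–O bond is untouched, so the carbinol keeps the epoxide configuration.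

Step 9
Reactants: 10 (1S,4S,5S)-5-chloro-4-[(Z)-2-chloroethenyl]-4-methyl-2-methylidenecyclohexan-1-ol
Product: 11 (1S,2S,4R)-2,4-dichloro-1-[(Z)-2-chloroethenyl]-1-methyl-5-methylidenecyclohexane
Conditions: PPh3, Cl3CC(O)CCl3, CH2Cl2, −20 to 0 °C
Reagents that add atoms: hexachloroacetone O=C(C(Cl)(Cl)Cl)C(Cl)(Cl)Cl
Why: Appel-type chlorination (PPh3/hexachloroacetone): chloride should displace the axial alkoxyphosphonium group at C4 by SN2 with inversion under conditions known to keep allylic transposition low, which places C4–Cl cis to C6–Cl.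

Step 10
Reactants: 11 (1S,2S,4R)-2,4-dichloro-1-[(Z)-2-chloroethenyl]-1-methyl-5-methylidenecyclohexane
Product: 12 (1S,2R,4S,5S)-1-bromo-1-(bromomethyl)-2,4-dichloro-5-[(Z)-2-chloroethenyl]-5-methylcyclohexane (CNP0497262.2)
Conditions: Br2 (1.0 equiv), CH2Cl2, −78 °C, dark
Reagents that add atoms: bromine BrBr
Why: Electrophilic anti-addition of bromine: the 1,1-disubstituted alkene is far more nucleophilic than the chlorovinyl group, the bromonium should form on the face away from the axial chlorovinyl group, and bromide should open it at the tertiary carbon by axial attack, giving the axial C3–Br cis to C4–Cl with CH2Br equatorial.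

**Compound list**

1 | 3-methylanisole | COc1cccc(C)c1 | starting material
2 | 1-methoxy-5-methylcyclohexa-1,4-diene | COC1=CCC=C(C)C1 | intermediate
3 | 7-chloro-1-methoxy-3,7-dimethylbicyclo[4.1.0]hept-3-ene (racemic, both C7 epimers) | COC12CC(C)=CCC1C2(C)Cl | intermediate
4 | 1-methoxy-2,6-dimethylcyclohepta-2,5-dien-1-ol (hemiketal, not isolated) | COC1(O)C(C)=CCC=C(C)C1 | intermediate
5 | 2,6-dimethylcyclohepta-2,5-dien-1-one | O=C1C(C)=CCC=C(C)C1 | intermediate
6 | (R)-2,6-dimethylcyclohepta-2,5-dien-1-ol | O[C@H]1C(C)=CCC=C(C)C1 | intermediate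
7 | (1S,6S)-6-chloro-1,3-dimethylcyclohex-3-ene-1-carbaldehyde | C[C@@]1(C=O)CC(C)=CC[C@@H]1Cl | intermediate
8 | (4S,5S)-4-chloro-5-[(Z)-2-chloroethenyl]-1,5-dimethylcyclohex-1-ene | C[C@@]1(/C=C\Cl)CC(C)=CC[C@@H]1Cl | intermediate
9 | (1R,3S,4S,6S)-4-chloro-3-[(Z)-2-chloroethenyl]-1,3-dimethyl-7-oxabicyclo[4.1.0]heptane | C[C@@]1(/C=C\Cl)C[C@@]2(C)O[C@H]2C[C@@H]1Cl | intermediate
10 | (1S,4S,5S)-5-chloro-4-[(Z)-2-chloroethenyl]-4-methyl-2-methylidenecyclohexan-1-ol | C[C@@]1(/C=C\Cl)CC(=C)[C@@H](O)C[C@@H]1Cl | intermediate
11 | (1S,2S,4R)-2,4-dichloro-1-[(Z)-2-chloroethenyl]-1-methyl-5-methylidenecyclohexane | C[C@@]1(/C=C\Cl)CC(=C)[C@H](Cl)C[C@@H]1Cl | intermediate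
12 | (1S,2R,4S,5S)-1-bromo-1-(bromomethyl)-2,4-dichloro-5-[(Z)-2-chloroethenyl]-5-methylcyclohexane | C[C@@]1(/C=C\Cl)C[C@@](Br)(CBr)[C@H](Cl)C[C@@H]1Cl | target

Total step count: 10. Longest linear sequence: 10 steps (from 3-methylanisole).

**Steps most likely to fail**

Step 5 (proposed new method). Chlorine may be transferred to the remote trisubstituted alkene, hydride may migrate instead of the ring carbon, or the carbinol may be oxidised by the N-chloroimide. The fallback uses known chemistry and sets out from 6. Hydroxyl-directed epoxidation (VO(acac)2, t-BuOOH, CH2Cl2, 0 °C) should give the syn-epoxy alcohol (1R,2R,7S)-1,4-dimethyl-8-oxabicyclo[5.1.0]oct-4-en-2-ol F1. Silylation (TBSCl, imidazole, DMF) gives its TBS ether F2. Lewis-acid semipinacol ring contraction of this 2,3-epoxy silyl ether (BF3·OEt2, CH2Cl2, −78 °C) should give (1R,6S)-6-[(tert-butyldimethylsilyl)oxy]-1,3-dimethylcyclohex-3-ene-1-carbaldehyde F3, with oxygen cis to the formyl group. HF·pyridine frees (1R,6S)-6-hydroxy-1,3-dimethylcyclohex-3-ene-1-carbaldehyde F4. Stereoretentive chlorination through the chlorosulfite (SOCl2, cat. TiCl4, CH2Cl2, 0 °C) comes back to the route at 7.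

Step 9. Chloride may attack the exocyclic methylene carbon (allylic transposition), or the axial leaving group may ionise with loss of configuration. The fallback sets out from 10 and removes the allylic system before the substitution. Selective ozonolysis of the methylidene group (O3, CH2Cl2–MeOH, −78 °C; Me2S) gives the α-hydroxy ketone (2S,4S,5S)-4-chloro-5-[(Z)-2-chloroethenyl]-2-hydroxy-5-methylcyclohexan-1-one F7. Appel chlorination at the α-keto carbon (PPh3, CCl4), an SN2 process with inversion and no transposition pathway, gives (2R,4S,5S)-2,4-dichloro-5-[(Z)-2-chloroethenyl]-5-methylcyclohexan-1-one F8. Wittig methylenation (Ph3P=CH2, THF, −78 to 0 °C) comes back to the route at 11.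

Step 6. The Z/E selectivity of the chloromethylenation of the hindered aldehyde may be low. The fallback sets out from 7. Ohira–Bestmann homologation (dimethyl (1-diazo-2-oxopropyl)phosphonate, K2CO3, MeOH) gives the alkyne (4S,5S)-4-chloro-5-ethynyl-1,5-dimethylcyclohex-1-ene F5. Deprotonation and chlorination (LiHMDS, THF, −78 °C; NCS) give (4S,5S)-4-chloro-5-(chloroethynyl)-1,5-dimethylcyclohex-1-ene F6. Syn hydroboration and protodeboronation (Cy2BH, THF, 0 °C; AcOH) should give the Z-chloroalkene only, and the sequence comes back to the route at 8.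

**Further compounds**

F1 | step 5 | (1R,2R,7S)-1,4-dimethyl-8-oxabicyclo[5.1.0]oct-4-en-2-ol (epoxide syn to OH) | O[C@H]1[C@@]2(C)O[C@H]2CC=C(C)C1
F2 | step 5 | tert-butyl{[(1S,2R,7S)-1,4-dimethyl-8-oxabicyclo[5.1.0]oct-4-en-2-yl]oxy}dimethylsilane (epoxide syn to OTBS) | CC(C)(C)[Si](C)(C)O[C@H]1[C@@]2(C)O[C@H]2CC=C(C)C1
F3 | step 5 | (1R,6S)-6-[(tert-butyldimethylsilyl)oxy]-1,3-dimethylcyclohex-3-ene-1-carbaldehyde | C[C@@]1(C=O)CC(C)=CC[C@@H]1O[Si](C)(C)C(C)(C)C
F4 | step 5 | (1R,6S)-6-hydroxy-1,3-dimethylcyclohex-3-ene-1-carbaldehyde | C[C@@]1(C=O)CC(C)=CC[C@@H]1O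
F5 | step 6 | (4S,5S)-4-chloro-5-ethynyl-1,5-dimethylcyclohex-1-ene | C[C@@]1(C#C)CC(C)=CC[C@@H]1Cl
F6 | step 6 | (4S,5S)-4-chloro-5-(chloroethynyl)-1,5-dimethylcyclohex-1-ene | C[C@@]1(C#CCl)CC(C)=CC[C@@H]1Cl
F7 | step 9 | (2S,4S,5S)-4-chloro-5-[(Z)-2-chloroethenyl]-2-hydroxy-5-methylcyclohexan-1-one | C[C@@]1(/C=C\Cl)CC(=O)[C@@H](O)C[C@@H]1Cl
F8 | step 9 | (2R,4S,5S)-2,4-dichloro-5-[(Z)-2-chloroethenyl]-5-methylcyclohexan-1-one | C[C@@]1(/C=C\Cl)CC(=O)[C@H](Cl)C[C@@H]1Cl
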